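**Retrosynthetic overview**

- Feature: in the 2,3-dihydro-1,4-benzodioxine (O1, C2 with CH2OH, C3 with aryl, O4; ring A C4a–C8a, propenal on C6), C3 is benzylic and para to the free phenol of a syringyl ring whose two ortho-methoxy groups are equivalent. A 4-hydroxy-3,5-dimethoxybenzyl ether on O4 therefore oxidises to a single quinone methide (no E/Z pair) with C3 electrophilic, while O1, ortho to O4 on ring A, can carry a CH2CHO arm whose α-carbon becomes C2.
- Key disconnection C2–C3: amine-catalysed ring-closing 1,6-addition of the enamine of the O1–CH2–CHO arm to that quinone methide. It closes the dioxane ring (the only ring made; ring A and the syringyl ring are bought) and sets C2 and C3.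
- Precursor: 3,4-dihydroxybenzaldehyde is alkylated at O-4 with a 2-silyloxyethyl bromide, joined at O-3 to silyl-protected syringyl alcohol by Mitsunobu reaction, and olefinated to an N-methoxy-N-methylacrylamide. The aldehyde arm is unmasked by mild acid and Dess–Martin oxidation, not by acetal hydrolysis, which the acid-labile benzyl aryl ether would not survive.
- End game: NaBH4 in the key-step flask fixes C2 as CH2OH, and i-Bu2AlH reduces the Weinreb amide directly to the enal, so no oxidant meets the p-hydroxybenzyl ether again.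

Key step: step 9

Assumption: the sense of induction is taken from the usual model for (S)-diarylprolinol silyl ethers (E-enamine, attack anti to the CPh2OTMS group), which predicts 2R in the ring-closed aldehyde; if the opposite sense were found, the (R)-catalyst would be used.

**Route**

Step 1
Reactants: 1 3,4-dihydroxybenzaldehyde; 2 (2-bromoethoxy)(tert-butyl)dimethylsilane
Product: 3 4-[2-(tert-butyldimethylsilyloxy)ethoxy]-3-hydroxybenzaldehyde
Conditions: NaHCO3 (1.5 equiv), NaI (0.2 equiv), DMF, 60 °C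
Reagents that add atoms: none
Why: Williamson etherification in which NaHCO3 deprotonates only the more acidic 4-OH (para to the formyl group), so the iodide formed in situ from 2 should alkylate O-4 and leave O-3 free.

Step 2
Reactants: 4 4-hydroxy-3,5-dimethoxybenzaldehyde (syringaldehyde)
Product: 5 4-(tert-butyldimethylsilyloxy)-3,5-dimethoxybenzaldehyde
Conditions: TBSCl, imidazole, DMF, rt
Reagents that add atoms: tert-butyldimethylsilyl chloride, CC(C)(C)[Si](C)(C)Cl
Why: Silylation of the phenol, giving a silyl ether that is flanked by two methoxy groups and should therefore last through the later basic and mildly acidic steps.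

Step 3
Reactants: 5 4-(tert-butyldimethylsilyloxy)-3,5-dimethoxybenzaldehyde
Product: 6 [4-(tert-butyldimethylsilyloxy)-3,5-dimethoxyphenyl]methanol
Conditions: NaBH4, MeOH–THF, 0 °C
Reagents that add atoms: none
Why: Hydride reduction of the aryl aldehyde by NaBH4, which should not touch the hindered aryl silyl ether at 0 °C.

Step 4
Reactants: 3 4-[2-(tert-butyldimethylsilyloxy)ethoxy]-3-hydroxybenzaldehyde; 6 [4-(tert-butyldimethylsilyloxy)-3,5-dimethoxyphenyl]methanol
Product: 7 3-{[4-(tert-butyldimethylsilyloxy)-3,5-dimethoxybenzyl]oxy}-4-[2-(tert-butyldimethylsilyloxy)ethoxy]benzaldehyde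
Conditions: PPh3, diisopropyl azodicarboxylate, THF, 0 °C → rt
Reagents that add atoms: none
Why: Mitsunobu etherification in which the 3-OH of 3 is the only acidic partner and displaces the activated primary benzylic alcohol of 6 under neutral conditions, which avoids a labile electron-rich benzyl halide and any base that could strip the aryl silyl ether.

Step 5
Reactants: 7 3-{[4-(tert-butyldimethylsilyloxy)-3,5-dimethoxybenzyl]oxy}-4-[2-(tert-butyldimethylsilyloxy)ethoxy]benzaldehyde; 8 diethyl {2-[methoxy(methyl)amino]-2-oxoethyl}phosphonate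
Product: 9 (E)-3-(3-{[4-(tert-butyldimethylsilyloxy)-3,5-dimethoxybenzyl]oxy}-4-[2-(tert-butyldimethylsilyloxy)ethoxy]phenyl)-N-methoxy-N-methylacrylamide
Conditions: NaH, THF, 0 °C → rt
Reagents that add atoms: none
Why: Horner–Wadsworth–Emmons olefination of the aryl aldehyde with the stabilised phosphonate anion, which should give the E-configured α,β-unsaturated Weinreb amide.

Step 6
Reactants: 9 (E)-3-(3-{[4-(tert-butyldimethylsilyloxy)-3,5-dimethoxybenzyl]oxy}-4-[2-(tert-butyldimethylsilyloxy)ethoxy]phenyl)-N-methoxy-N-methylacrylamide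
Product: 10 (E)-3-(3-{[4-(tert-butyldimethylsilyloxy)-3,5-dimethoxybenzyl]oxy}-4-(2-hydroxyethoxy)phenyl)-N-methoxy-N-methylacrylamide
Conditions: (1S)-(+)-camphor-10-sulfonic acid (0.1 equiv), MeOH–CH2Cl2 (1:1), 0 °C
Reagents that add atoms: none
Why: Acid-catalysed methanolysis should remove the primary alkyl silyl ether much faster than the hindered aryl silyl ether, and catalytic acid at 0 °C should leave the electron-rich benzyl aryl ether intact.

Step 7
Reactants: 10 (E)-3-(3-{[4-(tert-butyldimethylsilyloxy)-3,5-dimethoxybenzyl]oxy}-4-(2-hydroxyethoxy)phenyl)-N-methoxy-N-methylacrylamide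
Product: 11 (E)-3-(3-{[4-(tert-butyldimethylsilyloxy)-3,5-dimethoxybenzyl]oxy}-4-(2-oxoethoxy)phenyl)-N-methoxy-N-methylacrylamide
Conditions: Dess–Martin periodinane, NaHCO3, CH2Cl2, 0 °C → rt
Reagents that add atoms: none
Why: Dess–Martin oxidation of the primary alcohol to the aryloxyacetaldehyde under buffered, non-aqueous conditions that should not affect the silyl ether, the benzyl ether or the enamide.

Step 8
Reactants: 11 (E)-3-(3-{[4-(tert-butyldimethylsilyloxy)-3,5-dimethoxybenzyl]oxy}-4-(2-oxoethoxy)phenyl)-N-methoxy-N-methylacrylamide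
Product: 12 (E)-3-{3-[(4-hydroxy-3,5-dimethoxybenzyl)oxy]-4-(2-oxoethoxy)phenyl}-N-methoxy-N-methylacrylamide
Conditions: tetrabutylammonium fluoride (1.1 equiv), AcOH (1.3 equiv), THF, −20 → 0 °C; neutral work-up, used at once
Reagents that add atoms: none
Why: Fluoride cleavage of the aryl silyl ether buffered with acetic acid, so that the phenol is released protonated and the phenoxide can neither expel the ring-A aryloxide by 1,6-elimination nor trigger condensation of the aldehyde.

Step 9
Reactants: 12 (E)-3-{3-[(4-hydroxy-3,5-dimethoxybenzyl)oxy]-4-(2-oxoethoxy)phenyl}-N-methoxy-N-methylacrylamide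
Product: 15 (E)-3-[(2S,3S)-3-(4-hydroxy-3,5-dimethoxyphenyl)-2-(hydroxymethyl)-2,3-dihydro-1,4-benzodioxin-6-yl]-N-methoxy-N-methylacrylamide, via quinone methide 13 (not isolated), via trans-2-formylbenzodioxane 14 (not isolated)
Conditions: 2,3-dichloro-5,6-dicyano-1,4-benzoquinone (DDQ, 1.0 equiv), CH2Cl2 (0.02 M), 0 °C; then (S)-α,α-diphenylprolinol trimethylsilyl ether (20 mol%), −30 → 0 °C; then NaBH4, EtOH, −20 °C
Reagents that add atoms: none
Why: Proposed new method: DDQ, the limiting reagent and fully consumed before the amine is added, dehydrogenates the phenol to quinone methide 13, whose exocyclic carbon is C3 and carries O4; the secondary amine then condenses with the O1-bound aldehyde to an E-enamine whose carbon C2 adds to C3 in an intramolecular 1,6-(vinylogous Michael) addition that rearomatises the syringyl ring, and hydrolysis of the iminium ion returns the catalyst. The closest known reaction types are the intermolecular diarylprolinol-silyl-ether-catalysed 1,6-addition of aldehydes to isolable para-quinone methides and the DDQ-mediated oxidative α-alkylation of aldehydes with benzylic or oxocarbenium cations under amine catalysis, whereas a ring-closing version on a transient, aryloxy-substituted quinone methide has not been described. The dioxane ring closes in the 6-(enolexo)-exo-trig mode, with the enamine C=C and the quinone methide C=C both outside the new ring. C2 is set by the catalyst, whose CPh2OTMS group shields one face of the anti E-enamine so that C3 is taken on the open face (2R by the usual model), and C3 is set relative to C2 by a chair-like transition state that keeps the aryl group and the enamine unit pseudo-equatorial, which should lead to the trans (2R,3S) aldehyde 14. The step needs ring closure to outrun hydration of 13, intermolecular addition and a second oxidation; this is secured by the ortho relation of O1 and O4 on ring A (no other ring size is geometrically accessible), by high dilution, by DDQH2 acting as a mild acid that raises the oxocarbenium character of the aryloxy-deactivated quinone methide, and by having no DDQ left once the benzylic C3–H of the product exists. NaBH4 is added to the same flask because C2 of 14 is enolisable and O4 is a β-leaving group while C3 is fixed, so any later epimerisation at C2 would cost either the trans relation or the enantiomeric purity.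

Step 10
Reactants: 15 (E)-3-[(2S,3S)-3-(4-hydroxy-3,5-dimethoxyphenyl)-2-(hydroxymethyl)-2,3-dihydro-1,4-benzodioxin-6-yl]-N-methoxy-N-methylacrylamide
Product: 16 (E)-3-[(2S,3S)-3-(4-hydroxy-3,5-dimethoxyphenyl)-2-(hydroxymethyl)-2,3-dihydro-1,4-benzodioxin-6-yl]prop-2-enal (CNP0211211.1)
Conditions: i-Bu2AlH (4.5 equiv), THF, −78 °C; aq. KNaC4H4O6 (potassium sodium tartrate) work-up
Reagents that add atoms: none
Why: Partial reduction of the Weinreb amide, in which i-Bu2AlH (after the phenol and the alcohol have consumed two equivalents) adds once to give a chelated aluminium hemiaminal that should survive at −78 °C and release the E-enal only on work-up, leaving both stereocentres untouched.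

**Compound list**

1 | 3,4-dihydroxybenzaldehyde | O=Cc1ccc(O)c(O)c1 | starting material
2 | (2-bromoethoxy)(tert-butyl)dimethylsilane | CC(C)(C)[Si](C)(C)OCCBr | starting material
3 | 4-[2-(tert-butyldimethylsilyloxy)ethoxy]-3-hydroxybenzaldehyde | CC(C)(C)[Si](C)(C)OCCOc1ccc(C=O)cc1O | intermediate
4 | 4-hydroxy-3,5-dimethoxybenzaldehyde (syringaldehyde) | COc1cc(C=O)cc(OC)c1O | starting material
5 | 4-(tert-butyldimethylsilyloxy)-3,5-dimethoxybenzaldehyde | COc1cc(C=O)cc(OC)c1O[Si](C)(C)C(C)(C)C | intermediate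
6 | [4-(tert-butyldimethylsilyloxy)-3,5-dimethoxyphenyl]methanol | COc1cc(CO)cc(OC)c1O[Si](C)(C)C(C)(C)C | intermediate
7 | 3-{[4-(tert-butyldimethylsilyloxy)-3,5-dimethoxybenzyl]oxy}-4-[2-(tert-butyldimethylsilyloxy)ethoxy]benzaldehyde | O=Cc1ccc(OCCO[Si](C)(C)C(C)(C)C)c(OCc2cc(OC)c(O[Si](C)(C)C(C)(C)C)c(OC)c2)c1 | intermediate
8 | diethyl {2-[methoxy(methyl)amino]-2-oxoethyl}phosphonate | CCOP(=O)(CC(=O)N(C)OC)OCC | starting material
9 | (E)-3-(3-{[4-(tert-butyldimethylsilyloxy)-3,5-dimethoxybenzyl]oxy}-4-[2-(tert-butyldimethylsilyloxy)ethoxy]phenyl)-N-methoxy-N-methylacrylamide | CON(C)C(=O)/C=C/c1ccc(OCCO[Si](C)(C)C(C)(C)C)c(OCc2cc(OC)c(O[Si](C)(C)C(C)(C)C)c(OC)c2)c1 | intermediate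
10 | (E)-3-(3-{[4-(tert-butyldimethylsilyloxy)-3,5-dimethoxybenzyl]oxy}-4-(2-hydroxyethoxy)phenyl)-N-methoxy-N-methylacrylamide | CON(C)C(=O)/C=C/c1ccc(OCCO)c(OCc2cc(OC)c(O[Si](C)(C)C(C)(C)C)c(OC)c2)c1 | intermediate
11 | (E)-3-(3-{[4-(tert-butyldimethylsilyloxy)-3,5-dimethoxybenzyl]oxy}-4-(2-oxoethoxy)phenyl)-N-methoxy-N-methylacrylamide | CON(C)C(=O)/C=C/c1ccc(OCC=O)c(OCc2cc(OC)c(O[Si](C)(C)C(C)(C)C)c(OC)c2)c1 | intermediate
12 | (E)-3-{3-[(4-hydroxy-3,5-dimethoxybenzyl)oxy]-4-(2-oxoethoxy)phenyl}-N-methoxy-N-methylacrylamide (key-step precursor) | CON(C)C(=O)/C=C/c1ccc(OCC=O)c(OCc2cc(OC)c(O)c(OC)c2)c1 | intermediate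
13 | (E)-3-{3-[(3,5-dimethoxy-4-oxocyclohexa-2,5-dien-1-ylidene)methoxy]-4-(2-oxoethoxy)phenyl}-N-methoxy-N-methylacrylamide (quinone methide, not isolated) | CON(C)C(=O)/C=C/c1ccc(OCC=O)c(OC=C2C=C(OC)C(=O)C(OC)=C2)c1 | intermediate
14 | (E)-3-[(2R,3S)-2-formyl-3-(4-hydroxy-3,5-dimethoxyphenyl)-2,3-dihydro-1,4-benzodioxin-6-yl]-N-methoxy-N-methylacrylamide (trans, key-step product, not isolated) | COc1cc([C@@H]2Oc3cc(/C=C/C(=O)N(C)OC)ccc3O[C@H]2C=O)cc(OC)c1O | intermediate
15 | (E)-3-[(2S,3S)-3-(4-hydroxy-3,5-dimethoxyphenyl)-2-(hydroxymethyl)-2,3-dihydro-1,4-benzodioxin-6-yl]-N-methoxy-N-methylacrylamide | COc1cc([C@@H]2Oc3cc(/C=C/C(=O)N(C)OC)ccc3O[C@H]2CO)cc(OC)c1O | intermediate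
16 | (E)-3-[(2S,3S)-3-(4-hydroxy-3,5-dimethoxyphenyl)-2-(hydroxymethyl)-2,3-dihydro-1,4-benzodioxin-6-yl]prop-2-enal | COc1cc([C@@H]2Oc3cc(/C=C/C=O)ccc3O[C@H]2CO)cc(OC)c1O | target

**Step count**

Total step count: 10. Longest linear sequence: 9 steps (steps 2–10, from 4).

**Steps most likely to fail**

1. Step 9 (proposed new method). The aryloxy-stabilised quinone methide may add the enamine too slowly. Hydration by the water released on enamine formation (which cuts C3 off as an aldehyde), intermolecular addition, or poor facial selectivity could then dominate.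
Fallback (known chemistry; sets out from 5 and 8, rejoins at 15): both stereocentres would be set by an auxiliary-controlled boron syn-aldol (Evans aldol), and the dioxane ring closed at the O4–C4a bond.
   - Commercial 3-bromo-4-hydroxybenzaldehyde is O-alkylated with (R)-4-benzyl-3-(bromoacetyl)oxazolidin-2-one (K2CO3, acetone) to give the aryloxyacetyl oxazolidinone F1.
   - Olefination of its formyl group with 8 (LiCl, i-Pr2NEt, MeCN) gives the acrylamide F2.
   - The dibutylboron Z-enolate of F2 (Bu2BOTf, i-Pr2NEt, CH2Cl2, −78 °C) adds to aldehyde 5 to give the (2R,3S) syn-aldol adduct F3.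
   - NaBH4 in THF–H2O cleaves the auxiliary reductively to the (1S,2S) 1,3-diol F4.
   - TBSCl/imidazole silylates only the primary hydroxyl, giving the primary silyl ether F5.
   - Pd(OAc)2 with 2-(di-tert-butylphosphino)-1,1'-binaphthyl and K3PO4 in toluene at 70 °C joins the benzylic oxygen to the brominated ring carbon with retention at C3, giving the bis-silyl benzodioxane F6.
   - Tetrabutylammonium fluoride buffered with AcOH removes both silyl groups and gives 15.

2. Step 8. The freed phenol may fragment by 1,6-elimination of the ring-A aryloxide, and the aryloxyacetaldehyde may self-condense under fluoride.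
Fallback (sets out from 4, uses 3 and 8, rejoins at 12): the phenol would be carried as an allyl ether, which comes off without fluoride or base.
   - 4 is allylated (allyl bromide, K2CO3, DMF) to the allyl ether aldehyde F7 and reduced with NaBH4 to the benzyl alcohol F8.
   - Mitsunobu coupling of F8 with 3 gives the diaryl ether aldehyde F9.
   - Olefination with 8 (NaH, THF) gives the acrylamide F10.
   - Tetrabutylammonium fluoride removes the alkyl silyl ether to give the primary alcohol F11.
   - Dess–Martin oxidation gives the allyl-protected aldehyde F12.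
   - Pd(PPh3)4 with p-toluenesulfinic acid in CH2Cl2 transfers the allyl group to sulfur and releases 12 as the neutral phenol.

3. Step 1. The sluggish β-silyloxyethyl bromide may demand forcing conditions, under which regiocontrol is lost and alkylation occurs at O-3 or at both oxygens.
Fallback (sets out from 2, rejoins at 3): the two oxygens would be told apart in the starting material.
   - Commercial 3-(benzyloxy)-4-hydroxybenzaldehyde is alkylated with 2 (K2CO3, NaI, DMF, 80 °C) to give the benzyl-protected ether F13.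
   - Hydrogenolysis (H2, Pd/C, EtOAc) removes the benzyl group and gives 3.

Further compounds
F1 | step 9 | (R)-4-benzyl-3-[2-(2-bromo-4-formylphenoxy)acetyl]oxazolidin-2-one | O=Cc1ccc(OCC(=O)N2[C@H](Cc3ccccc3)COC2=O)c(Br)c1
F2 | step 9 | (E)-3-(4-{2-[(R)-4-benzyl-2-oxooxazolidin-3-yl]-2-oxoethoxy}-3-bromophenyl)-N-methoxy-N-methylacrylamide | CON(C)C(=O)/C=C/c1ccc(OCC(=O)N2[C@H](Cc3ccccc3)COC2=O)c(Br)c1
F3 | step 9 | (E)-3-[4-({(2R,3S)-1-[(R)-4-benzyl-2-oxooxazolidin-3-yl]-3-[4-(tert-butyldimethylsilyloxy)-3,5-dimethoxyphenyl]-3-hydroxy-1-oxopropan-2-yl}oxy)-3-bromophenyl]-N-methoxy-N-methylacrylamide | CON(C)C(=O)/C=C/c1ccc(O[C@H]([C@@H](O)c2cc(OC)c(O[Si](C)(C)C(C)(C)C)c(OC)c2)C(=O)N2[C@H](Cc3ccccc3)COC2=O)c(Br)c1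
F4 | step 9 | (E)-3-[3-bromo-4-({(1S,2S)-1-[4-(tert-butyldimethylsilyloxy)-3,5-dimethoxyphenyl]-1,3-dihydroxypropan-2-yl}oxy)phenyl]-N-methoxy-N-methylacrylamide | CON(C)C(=O)/C=C/c1ccc(O[C@H]([C@@H](O)c2cc(OC)c(O[Si](C)(C)C(C)(C)C)c(OC)c2)CO)c(Br)c1
F5 | step 9 | (E)-3-[3-bromo-4-({(1S,2S)-3-(tert-butyldimethylsilyloxy)-1-[4-(tert-butyldimethylsilyloxy)-3,5-dimethoxyphenyl]-1-hydroxypropan-2-yl}oxy)phenyl]-N-methoxy-N-methylacrylamide | CON(C)C(=O)/C=C/c1ccc(O[C@H]([C@@H](O)c2cc(OC)c(O[Si](C)(C)C(C)(C)C)c(OC)c2)CO[Si](C)(C)C(C)(C)C)c(Br)c1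
F6 | step 9 | (E)-3-[(2S,3S)-2-[(tert-butyldimethylsilyloxy)methyl]-3-[4-(tert-butyldimethylsilyloxy)-3,5-dimethoxyphenyl]-2,3-dihydro-1,4-benzodioxin-6-yl]-N-methoxy-N-methylacrylamide | COc1cc([C@@H]2Oc3cc(/C=C/C(=O)N(C)OC)ccc3O[C@H]2CO[Si](C)(C)C(C)(C)C)cc(OC)c1O[Si](C)(C)C(C)(C)C
F7 | step 8 | 4-(allyloxy)-3,5-dimethoxybenzaldehyde | C=CCOc1c(OC)cc(C=O)cc1OC
F8 | step 8 | [4-(allyloxy)-3,5-dimethoxyphenyl]methanol | C=CCOc1c(OC)cc(CO)cc1OC
F9 | step 8 | 3-{[4-(allyloxy)-3,5-dimethoxybenzyl]oxy}-4-[2-(tert-butyldimethylsilyloxy)ethoxy]benzaldehyde | O=Cc1ccc(OCCO[Si](C)(C)C(C)(C)C)c(OCc2cc(OC)c(OCC=C)c(OC)c2)c1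
F10 | step 8 | (E)-3-(3-{[4-(allyloxy)-3,5-dimethoxybenzyl]oxy}-4-[2-(tert-butyldimethylsilyloxy)ethoxy]phenyl)-N-methoxy-N-methylacrylamide | CON(C)C(=O)/C=C/c1ccc(OCCO[Si](C)(C)C(C)(C)C)c(OCc2cc(OC)c(OCC=C)c(OC)c2)c1
F11 | step 8 | (E)-3-(3-{[4-(allyloxy)-3,5-dimethoxybenzyl]oxy}-4-(2-hydroxyethoxy)phenyl)-N-methoxy-N-methylacrylamide | CON(C)C(=O)/C=C/c1ccc(OCCO)c(OCc2cc(OC)c(OCC=C)c(OC)c2)c1
F12 | step 8 | (E)-3-(3-{[4-(allyloxy)-3,5-dimethoxybenzyl]oxy}-4-(2-oxoethoxy)phenyl)-N-methoxy-N-methylacrylamide | CON(C)C(=O)/C=C/c1ccc(OCC=O)c(OCc2cc(OC)c(OCC=C)c(OC)c2)c1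
F13 | step 1 | 3-(benzyloxy)-4-[2-(tert-butyldimethylsilyloxy)ethoxy]benzaldehyde | O=Cc1ccc(OCCO[Si](C)(C)C(C)(C)C)c(OCc2ccccc2)c1
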